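**Plan**

- Retrosynthesis: the benzyl ethers and the C4'–OH are cut first, which leads back to a 1,4-epoxy bridge. Then C1'–C8a' and C4'–C4a' of the naphthalene are cut (3-methoxybenzyne plus a 2-furyl group), then the C4–furyl bond (o-quinone methide plus furylboronate). The remaining tetralone comes from naphthazarin.
- Enabling feature: naphthalene ring C1'–C4' carries only the tetralone link at C1' and OH at C4' (para to it), while OMe sits on the peri carbon C8' of the other ring. This is the pattern of an acid-opened adduct of 3-methoxybenzyne with a 2-substituted furan.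
- Forward: the tetralone bicycle is present from the start (naphthazarin, two reductions, ethyl ether at C4). The furan is attached at C4 and the phenols are benzylated. The aryne cycloaddition then closes the carbocycle C1'–C2'–C3'–C4'–C4a'–C8a', acid turns the oxygen-bridged adduct into the 1-naphthol, and hydrogenolysis frees the phenols.
- Stereochemistry: the only stereocentre, C4, is set in step 5 by a chiral biphenol catalyst during furyl transfer to the o-quinone methide. It is a spectator afterwards (R in the furan series, S in the target, same spatial arrangement). The two bridgehead centres of the cycloadduct are erased on aromatisation.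

Key step: step 7

Remark: the sense of induction of the biphenol catalyst at this methide is assumed; (S)-3,3'-dibromo-BINOL is written, and its antipode is used instead if it proves to deliver the (4S)-furyl compound.

**Route**

Step 1
Reactants: 1 naphthazarin (5,8-dihydroxynaphthalene-1,4-dione)
Product: 3 5,8-dihydroxy-2,3-dihydronaphthalene-1,4-dione, via naphthalene-1,4,5,8-tetrol 2 (not isolated)
Conditions: SnCl2·2H2O, 4 M aq. HCl, reflux, Ar
Reagents that add atoms: none
Why: Quinone reduction by divalent tin gives the tetrol, which ketonises under the acid to the doubly chelated diketo tautomer (the classical leuco-naphthazarin preparation).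

Step 2
Reactants: 3 5,8-dihydroxy-2,3-dihydronaphthalene-1,4-dione
Product: 4 rac-4,5,8-trihydroxy-3,4-dihydronaphthalen-1(2H)-one
Conditions: NaBH4 (1.0 equiv), THF–EtOH, −40 °C, Ar; AcOH quench
Reagents that add atoms: none
Why: Borohydride reduction of one of two equivalent aryl ketones; after the first reduction the remaining carbonyl loses the activation by its ortho-acyl partner, so mono-reduction should be controllable by stoichiometry and temperature, and the racemic carbinol centre needs no control.

Step 3
Reactants: 4 rac-4,5,8-trihydroxy-3,4-dihydronaphthalen-1(2H)-one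
Product: 5 rac-4-ethoxy-5,8-dihydroxy-3,4-dihydronaphthalen-1(2H)-one
Conditions: EtOH (solvent), p-TsOH·H2O (cat.), 20 °C, short contact; NaHCO3
Reagents that add atoms: ethanol, CCO
Why: Acid-catalysed SN1 etherification of an o-hydroxybenzylic alcohol; the C5 hydroxyl stabilises the benzylic cation (o-quinone methide character) and the solvent ethanol should capture it faster than a C3 proton is lost.

Step 4
Reactants: 6 furan-2-boronic acid
Product: 7 dipropan-2-yl furan-2-ylboronate
Conditions: i-PrOH, toluene, reflux with azeotropic removal of water; concentrate, keep under Ar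
Reagents that add atoms: propan-2-ol, CC(C)O
Why: Boronic acid esterification driven by removal of water, giving the acyclic boronate that exchanges readily with phenols and biphenols.

Step 5
Reactants: 5 rac-4-ethoxy-5,8-dihydroxy-3,4-dihydronaphthalen-1(2H)-one; 7 dipropan-2-yl furan-2-ylboronate
Product: 9 (4R)-4-(furan-2-yl)-5,8-dihydroxy-3,4-dihydronaphthalen-1(2H)-one, via 8-hydroxy-2,3-dihydronaphthalene-1,5-dione 8 (not isolated)
Conditions: 7 (2 equiv), (S)-3,3'-dibromo-BINOL (15 mol %), 4 Å MS, PhCF3, 40 °C; aq. work-up
Reagents that add atoms: none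
Why: Proposed new method: the C5 phenol and the biphenol exchange onto boron of 7, the resulting Lewis-acidic mixed boronate assists loss of ethoxide from C4 to give methide 8 as a tight ion pair with the chiral borate, and the furyl group then migrates from boron to C4 on the face left open by the 3,3'-dibromobiphenol, which sets the (4R)-centre; the closest known reaction type is the chiral-biphenol-catalysed enantioselective addition of aryl- and alkenylboronates to o-quinone methides generated from aryl-substituted 2-(ethoxymethyl)phenols, here extended to a ring-embedded methide that bears β-hydrogens and a ring ketone.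

Step 6
Reactants: 9 (4R)-4-(furan-2-yl)-5,8-dihydroxy-3,4-dihydronaphthalen-1(2H)-one
Product: 10 (4R)-5,8-bis(benzyloxy)-4-(furan-2-yl)-3,4-dihydronaphthalen-1(2H)-one
Conditions: BnBr, K2CO3, n-Bu4NI (cat.), DMF, 50 °C, Ar
Reagents that add atoms: benzyl bromide, BrCc1ccccc1
Why: Williamson ether synthesis on both phenols (the chelated C8 hydroxyl needs the warm DMF conditions); C4 has no acidic hydrogen under carbonate base, so its configuration is retained.

Step 7
Reactants: 10 (4R)-5,8-bis(benzyloxy)-4-(furan-2-yl)-3,4-dihydronaphthalen-1(2H)-one; 11 3-methoxy-2-(trimethylsilyl)phenyl trifluoromethanesulfonate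
Product: 13 (4R)-5,8-bis(benzyloxy)-4-[(1R,4R)-8-methoxy-1,4-dihydro-1,4-epoxynaphthalen-1-yl]-3,4-dihydronaphthalen-1(2H)-one, via 3-methoxybenzyne 12 (not isolated)
Conditions: 11 (1.8 equiv, slow addition), CsF (4 equiv), MeCN, rt
Reagents that add atoms: none
Why: CsF desilylates 11 and triflate leaves, releasing 3-methoxybenzyne 12, which adds across the two furan α-carbons of 10 in a concerted, asynchronous [4+2] cycloaddition; the closest known reaction type is the aryne–furan Diels–Alder reaction of fluoride-generated arynes with 2-alkylfurans. The single new ring, the carbocycle C1'–C2'–C3'–C4'–C4a'–C8a', closes intermolecularly by formation of C1'–C8a' and C4'–C4a' in the one cycloaddition event, the furan oxygen remaining as the 1,4-epoxy bridge. The two new bridgehead centres C1' and C4' are held cis by the suprafacial addition and the bridge; which furan face reacts relative to C4 is left uncontrolled on purpose (13 is expected together with its (1S,4S) bridgehead isomer), since both centres become sp2 in step 8, and C4 has no pathway to epimerise under CsF in MeCN. The selectivity the step needs is regiochemical: the σ-withdrawing methoxy group distorts the aryne so that the carbon meta to it is the more electrophilic, the more nucleophilic unsubstituted α-carbon of the 2-alkylfuran bonds there in the earlier-formed bond, and the substituted α-carbon is thereby joined to the aryne carbon next to OMe, which places C8'–OMe peri to C1'. This polar bias works against the bulk of the tetralonyl group, so some reverse-oriented adduct has to be reckoned with and would be removed by chromatography after step 8. The benzyl ethers keep the phenols from adding to the aryne, and slow addition of 11 keeps the aryne concentration low so that the furan, the best arynophile present, captures it.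

Step 8
Reactants: 13 (4R)-5,8-bis(benzyloxy)-4-[(1R,4R)-8-methoxy-1,4-dihydro-1,4-epoxynaphthalen-1-yl]-3,4-dihydronaphthalen-1(2H)-one
Product: 14 (4S)-5,8-bis(benzyloxy)-4-(4-hydroxy-8-methoxynaphthalen-1-yl)-3,4-dihydronaphthalen-1(2H)-one
Conditions: CF3CO2H (2 equiv), CH2Cl2, 0 °C → rt
Reagents that add atoms: none
Why: Acid-catalysed isomerisation of a bridgehead-substituted 1,4-epoxy-1,4-dihydronaphthalene to a 1-naphthol: protonation of the bridge oxygen, heterolysis of the tertiary C1'–O bond (cation stabilised by the allyl system and the ortho-methoxy arene) and loss of the C4' proton aromatise the ring with OH left at C4'; both bridgehead isomers converge and C4 is untouched (its descriptor becomes S only because the naphthyl group ranks below C4a).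

Step 9
Reactants: 14 (4S)-5,8-bis(benzyloxy)-4-(4-hydroxy-8-methoxynaphthalen-1-yl)-3,4-dihydronaphthalen-1(2H)-one
Product: 15 (4S)-5,8-dihydroxy-4-(4-hydroxy-8-methoxynaphthalen-1-yl)-3,4-dihydronaphthalen-1(2H)-one
Conditions: H2 (1 atm), 10% Pd/C, EtOAc–MeOH, rt
Reagents that add atoms: none
Why: Catalytic hydrogenolysis of the two aryl benzyl ethers under mild, neutral conditions that should leave the aryl ketone, the naphthalene, the methyl ether and the C4–H centre untouched.

**Compound list**

1 | naphthazarin (5,8-dihydroxynaphthalene-1,4-dione) | O=C1C=CC(=O)c2c(O)ccc(O)c12 | starting material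
2 | naphthalene-1,4,5,8-tetrol | Oc1ccc(O)c2c(O)ccc(O)c12 | intermediate (not isolated)
3 | 5,8-dihydroxy-2,3-dihydronaphthalene-1,4-dione | O=C1CCC(=O)c2c(O)ccc(O)c12 | intermediate
4 | rac-4,5,8-trihydroxy-3,4-dihydronaphthalen-1(2H)-one (racemic) | OC1CCC(=O)c2c(O)ccc(O)c12 | intermediate
5 | rac-4-ethoxy-5,8-dihydroxy-3,4-dihydronaphthalen-1(2H)-one (racemic) | CCOC1CCC(=O)c2c(O)ccc(O)c12 | intermediate
6 | furan-2-boronic acid | OB(O)c1ccco1 | starting material
7 | dipropan-2-yl furan-2-ylboronate | CC(C)OB(OC(C)C)c1ccco1 | intermediate
8 | 8-hydroxy-2,3-dihydronaphthalene-1,5-dione (the o-quinone methide) | O=C1CCC=C2C(=O)C=CC(O)=C12 | intermediate (not isolated)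
9 | (4R)-4-(furan-2-yl)-5,8-dihydroxy-3,4-dihydronaphthalen-1(2H)-one | o1cccc1[C@@H]2CCC(=O)c3c(O)ccc(O)c32 | intermediate
10 | (4R)-5,8-bis(benzyloxy)-4-(furan-2-yl)-3,4-dihydronaphthalen-1(2H)-one | o1cccc1[C@@H]2CCC(=O)c3c(OCc4ccccc4)ccc(OCc5ccccc5)c32 | intermediate
11 | 3-methoxy-2-(trimethylsilyl)phenyl trifluoromethanesulfonate | COc1cccc(OS(=O)(=O)C(F)(F)F)c1[Si](C)(C)C | starting material
12 | 3-methoxybenzyne | COC1=CC=CC#C1 | intermediate (not isolated)
13 | (4R)-5,8-bis(benzyloxy)-4-[(1R,4R)-8-methoxy-1,4-dihydro-1,4-epoxynaphthalen-1-yl]-3,4-dihydronaphthalen-1(2H)-one (drawn isomer; accompanied by the (1S,4S) bridgehead isomer, both carried on) | COc1cccc2[C@H]3C=C[C@@](O3)([C@@H]4CCC(=O)c5c(OCc6ccccc6)ccc(OCc7ccccc7)c54)c12 | intermediate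
14 | (4S)-5,8-bis(benzyloxy)-4-(4-hydroxy-8-methoxynaphthalen-1-yl)-3,4-dihydronaphthalen-1(2H)-one | COc1cccc2c(O)ccc([C@@H]3CCC(=O)c4c(OCc5ccccc5)ccc(OCc6ccccc6)c43)c12 | intermediate
15 | (4S)-5,8-dihydroxy-4-(4-hydroxy-8-methoxynaphthalen-1-yl)-3,4-dihydronaphthalen-1(2H)-one | COc1cccc2c(O)ccc([C@@H]3CCC(=O)c4c(O)ccc(O)c43)c12 | target

**Step count**

Total: 9 steps. Longest linear sequence: 8 steps (1, 2, 3, 5, 6, 7, 8, 9); step 4 is a one-step side branch.

**Steps most likely to fail**

Step 5 (proposed new method). Methide 8 may lose a C3 proton and aromatise to the naphthalene faster than the furyl group is transferred, or the catalyst may discriminate the faces of this ring-embedded methide poorly. The fallback uses known chemistry, sets out from 5 and returns at 10. Ether 5 is ionised with Sc(OTf)3 (cat.) in CH2Cl2 at 0 °C in a large excess of furan. This Lewis-acid Friedel–Crafts alkylation, in which the excess furan outcompetes proton loss, should give racemic 4-(furan-2-yl)-5,8-dihydroxy-3,4-dihydronaphthalen-1(2H)-one F1. Benzylation under the conditions of step 6 would give racemic 5,8-bis(benzyloxy)-4-(furan-2-yl)-3,4-dihydronaphthalen-1(2H)-one F2. Preparative chromatography on a polysaccharide chiral stationary phase then separates 10 from its enantiomer (4S)-5,8-bis(benzyloxy)-4-(furan-2-yl)-3,4-dihydronaphthalen-1(2H)-one F3. The absolute configuration of the fraction carried on is to be secured before step 7.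

Step 7. The aryne may add in the reverse orientation, the bulky C4 substituent steering the substituted bridgehead away from the methoxy-bearing carbon against the polar bias. The fallback sets out from 10 and returns at 14. It uses an aryne blocked on the side remote from OMe, whose precursor is made beforehand from commercial 2-bromo-5-methoxyphenol:

- TBSCl and imidazole give tert-butyl(2-bromo-5-methoxyphenoxy)dimethylsilane F4.
- Bromine–lithium exchange with n-BuLi triggers a retro-Brook O→C silyl shift to 2-(tert-butyldimethylsilyl)-5-methoxyphenol F5.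
- i-PrNCO and Et3N give 2-(tert-butyldimethylsilyl)-5-methoxyphenyl propan-2-ylcarbamate F6.
- In-situ N-silylation (TBSOTf, TMEDA), ortho-lithiation between the two oxygens (n-BuLi, −78 °C) and TMSCl give 6-(tert-butyldimethylsilyl)-3-methoxy-2-(trimethylsilyl)phenyl propan-2-ylcarbamate F7.
- DBU and Et2NH, then PhNTf2, give 6-(tert-butyldimethylsilyl)-3-methoxy-2-(trimethylsilyl)phenyl trifluoromethanesulfonate F8.

With CsF in MeCN only the trimethylsilyl group flanked by two oxygens should be cleaved, releasing 3-(tert-butyldimethylsilyl)-6-methoxybenzyne F9. The bulky silyl group next to one aryne carbon forces the substituted furan carbon onto the other, methoxy-flanked carbon (steric control known for 3-silylbenzynes with 2-substituted furans). The σ-donating silicon also polarises the aryne in the same sense as the methoxy group. With 10 this should give (4R)-5,8-bis(benzyloxy)-4-[(1R,4R)-5-(tert-butyldimethylsilyl)-8-methoxy-1,4-dihydro-1,4-epoxynaphthalen-1-yl]-3,4-dihydronaphthalen-1(2H)-one F10 (with its bridgehead isomer). CF3CO2H opens it to (4S)-5,8-bis(benzyloxy)-4-[5-(tert-butyldimethylsilyl)-4-hydroxy-8-methoxynaphthalen-1-yl]-3,4-dihydronaphthalen-1(2H)-one F11. Continued exposure to CF3CO2H (ipso-protonation para to the methoxy group) or, failing that, TBAF (C→O silyl shift assisted by the peri hydroxyl) removes the silyl group and gives 14.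

Step 3. Under acid, irreversible loss of a C3 proton from the benzylic cation (dehydration and aromatisation of the tetralone ring) may compete with the reversible ether formation. The fallback sets out from 4 and returns at 9, with no separate ether. Triol 4 is submitted directly to the conditions of step 5 with 7 (3 equiv) and extra 4 Å MS. The boronate condenses with the o-hydroxybenzylic alcohol and the biphenol-bound boron ionises the benzylic C–O bond to methide 8 in situ. This is the way o-quinone methides arise in boronate additions run from a phenol and an aldehyde. No compound outside the list is made (entry F0).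

**Further compounds**

F1 | step 5 | racemic 4-(furan-2-yl)-5,8-dihydroxy-3,4-dihydronaphthalen-1(2H)-one | O=C1CCC(c2ccco2)c2c(O)ccc(O)c12
F2 | step 5 | racemic 5,8-bis(benzyloxy)-4-(furan-2-yl)-3,4-dihydronaphthalen-1(2H)-one | O=C1CCC(c2ccco2)c2c(OCc3ccccc3)ccc(OCc3ccccc3)c12
F3 | step 5 | (4S)-5,8-bis(benzyloxy)-4-(furan-2-yl)-3,4-dihydronaphthalen-1(2H)-one | o1cccc1[C@H]2CCC(=O)c3c(OCc4ccccc4)ccc(OCc5ccccc5)c32
F4 | step 7 | tert-butyl(2-bromo-5-methoxyphenoxy)dimethylsilane | COc1ccc(Br)c(O[Si](C)(C)C(C)(C)C)c1
F5 | step 7 | 2-(tert-butyldimethylsilyl)-5-methoxyphenol | COc1ccc([Si](C)(C)C(C)(C)C)c(O)c1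
F6 | step 7 | 2-(tert-butyldimethylsilyl)-5-methoxyphenyl propan-2-ylcarbamate | COc1ccc([Si](C)(C)C(C)(C)C)c(OC(=O)NC(C)C)c1
F7 | step 7 | 6-(tert-butyldimethylsilyl)-3-methoxy-2-(trimethylsilyl)phenyl propan-2-ylcarbamate | COc1ccc([Si](C)(C)C(C)(C)C)c(OC(=O)NC(C)C)c1[Si](C)(C)C
F8 | step 7 | 6-(tert-butyldimethylsilyl)-3-methoxy-2-(trimethylsilyl)phenyl trifluoromethanesulfonate | COc1ccc([Si](C)(C)C(C)(C)C)c(OS(=O)(=O)C(F)(F)F)c1[Si](C)(C)C
F9 | step 7 | 3-(tert-butyldimethylsilyl)-6-methoxybenzyne | COC1=CC=C([Si](C)(C)C(C)(C)C)C#C1
F10 | step 7 | (4R)-5,8-bis(benzyloxy)-4-[(1R,4R)-5-(tert-butyldimethylsilyl)-8-methoxy-1,4-dihydro-1,4-epoxynaphthalen-1-yl]-3,4-dihydronaphthalen-1(2H)-one | COc1ccc([Si](C)(C)C(C)(C)C)c2[C@H]3C=C[C@@](O3)([C@@H]4CCC(=O)c5c(OCc6ccccc6)ccc(OCc7ccccc7)c54)c12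
F11 | step 7 | (4S)-5,8-bis(benzyloxy)-4-[5-(tert-butyldimethylsilyl)-4-hydroxy-8-methoxynaphthalen-1-yl]-3,4-dihydronaphthalen-1(2H)-one | COc1ccc([Si](C)(C)C(C)(C)C)c2c(O)ccc([C@@H]3CCC(=O)c4c(OCc5ccccc5)ccc(OCc6ccccc6)c43)c12
F0 | step 3 | none | none
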